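**Plan**
- Retrosynthesis: the C1–C7 bond of the cyclopentanone ring is cut together with the C–O bond of the tertiary alcohol, giving an achiral 6,6-diprenyl acyl-trione. Next the two C–prenyl bonds at its quaternary carbon are cut, then the aryl–acyl bond, leading to 2-methylphloroglucinol.
- Forward: the aromatic ring is acylated, then dearomatised by double prenylation to the six-membered trione ring, then brominated at C4. The five-membered ring is closed last by a 5-exo radical cyclization with capture of O2.
- Enabling feature: the flat trione ring is a mirror plane through C6, so the two prenyl groups are enantiotopic. The radical carbon C4 lies 1,3 to C6 across the C5 carbonyl, so attack on the CH carbon of either prenyl group gives the bicyclo[3.2.1]octane with C5 as the one-carbon bridge.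
- Stereochemistry: all three stereocentres arise in the key step. A chiral magnesium bis(oxazoline) chelate at the 2-acyl-1,3-dione unit next to C4 selects one prenyl group (C1 and C5 of the target); the exo transition state sets C7.

Key step: step 4

Remark: the triketones are written as one enol tautomer throughout, and the bis(oxazoline) antipode whose magnesium chelate leaves open the ring face needed for the target is the one used.

Step 1
Reactants: 1 2-methylbenzene-1,3,5-triol (2-methylphloroglucinol); 2 2-methylpropanoyl chloride (isobutyryl chloride)
Product: 3 2-methyl-1-(2,4,6-trihydroxy-3-methylphenyl)propan-1-one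
Conditions: AlCl3 (4 equiv), PhNO2–CH2Cl2, 0 to 45 °C; then ice, aq. HCl
Reagents that add atoms: none
Why: Friedel–Crafts acylation at one of the two equivalent free ring carbons of the triol, after which the chelated aryl ketone is deactivated toward a second acylation; no stereocentre arises.

Step 2
Reactants: 3 2-methyl-1-(2,4,6-trihydroxy-3-methylphenyl)propan-1-one; 4 1-bromo-3-methylbut-2-ene (prenyl bromide, 2.2 equiv)
Product: 5 3,5-dihydroxy-4-methyl-6,6-bis(3-methylbut-2-en-1-yl)-2-(2-methylpropanoyl)cyclohexa-2,4-dien-1-one (achiral)
Conditions: NaOMe (3 equiv), MeOH, 0 to 23 °C; then aq. HCl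
Reagents that add atoms: none
Why: Dearomative double C-alkylation (SN2 of the phenolate carbon on the allylic bromide): the first prenyl group enters at the only ring carbon that bears hydrogen, the re-formed phenolate is alkylated again at the same carbon in the protic medium that favours C- over O-alkylation, and the product is achiral because the flat ring is a mirror plane relating the two prenyl groups.

Step 3
Reactants: 5 3,5-dihydroxy-4-methyl-6,6-bis(3-methylbut-2-en-1-yl)-2-(2-methylpropanoyl)cyclohexa-2,4-dien-1-one
Product: 6 rac-4-bromo-3-hydroxy-4-methyl-6,6-bis(3-methylbut-2-en-1-yl)-2-(2-methylpropanoyl)cyclohex-2-ene-1,5-dione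
Conditions: NBS (1.0 equiv), CH2Cl2, −78 °C, dark; cold work-up, used at once
Reagents that add atoms: N-bromosuccinimide, O=C1CCC(=O)N1Br
Why: Electrophilic α-bromination of a 1,3-dicarbonyl enol: C4 is the only enolic ring carbon that still carries hydrogen and should react at −78 °C faster than the trisubstituted alkenes; the new C4 stereocentre may be racemic because it is erased when the radical forms.

Step 4
Reactants: 6 rac-4-bromo-3-hydroxy-4-methyl-6,6-bis(3-methylbut-2-en-1-yl)-2-(2-methylpropanoyl)cyclohex-2-ene-1,5-dione
Product: 8 (1R,5R,7R)-2-hydroxy-7-(2-hydroxypropan-2-yl)-1-methyl-5-(3-methylbut-2-en-1-yl)-3-(2-methylpropanoyl)bicyclo[3.2.1]oct-2-ene-4,8-dione (the target), via tertiary hydroperoxide 7 (not isolated)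
Conditions: Mg(ClO4)2 (1.1 equiv), chiral 2,2'-(propane-2,2-diyl)bis(4-tert-butyl-4,5-dihydro-1,3-oxazole) (1.2 equiv, one enantiomer, of the sense that gives 8), 4 Å molecular sieves, CH2Cl2–toluene, −78 °C; Et3B (slow addition), O2 (1 atm), −78 °C; then Me2S, −78 to 0 °C; aqueous work-up (metal salt and ligand recovered unchanged)
Reagents that add atoms: dioxygen, O=O
Why: Proposed new method: an ethyl radical from Et3B/O2 abstracts bromine from 6 and gives the planar C4 radical while Mg(ClO4)2 carrying the bis(oxazoline) is chelated by the isobutyryl oxygen and the ring oxygen on C3, next to C4; the radical adds to the CH carbon of one prenyl group, the tertiary radical so formed is captured by O2, the peroxyl radical passes the chain on through Et3B, and Me2S reduces hydroperoxide 7 to the alcohol. The closest known reaction type is the chiral-Lewis-acid-controlled atom-transfer radical cyclization of 2-bromo-1,3-dicarbonyl compounds started by Et3B/O2, joined here to the known O2 capture of a cyclized radical; what is new is its use on a cyclic 2-acyl-1,3-dione to choose between two enantiotopic alkenes. The five-membered ring (C4, C5, C6 of 6 and the CH2 and CH carbons of the prenyl group) closes in the 5-exo-trig mode and no other ring is formed. C1 and C5 of 8 are fixed together by which prenyl group is attacked, that is by the face of C4 that the tert-butyl group of the ligand leaves open: it must be the prenyl group pointing to the viewer when the ring of 6 is drawn flat with C1 (the carbonyl between C6 and the acyl-bearing C2) to C6 running clockwise. C7 is fixed by the exo transition state, in which the CMe2 end of the alkene points past the C5 carbonyl and away from the metal-bearing C3–O side. The step needs enantiotopic group selection, exo over endo closure, O2 capture of the tertiary radical before a second cyclization onto the remaining prenyl group, and cyclization before O2 capture at C4; the chelate next to C4, the steric load at the C3 oxygen, the O2 atmosphere and the intramolecular rate are meant to secure these in that order.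

**Compound list**
1 | 2-methylbenzene-1,3,5-triol (2-methylphloroglucinol) | Cc1c(O)cc(O)cc1O | starting material
2 | 2-methylpropanoyl chloride (isobutyryl chloride) | CC(C)C(Cl)=O | starting material
3 | 2-methyl-1-(2,4,6-trihydroxy-3-methylphenyl)propan-1-one | CC(C)C(=O)c1c(O)cc(O)c(C)c1O | intermediate
4 | 1-bromo-3-methylbut-2-ene (prenyl bromide) | CC(C)=CCBr | starting material
5 | 3,5-dihydroxy-4-methyl-6,6-bis(3-methylbut-2-en-1-yl)-2-(2-methylpropanoyl)cyclohexa-2,4-dien-1-one (achiral) | CC(C)C(=O)C1=C(O)C(C)=C(O)C(CC=C(C)C)(CC=C(C)C)C1=O | intermediate
6 | rac-4-bromo-3-hydroxy-4-methyl-6,6-bis(3-methylbut-2-en-1-yl)-2-(2-methylpropanoyl)cyclohex-2-ene-1,5-dione | CC(C)C(=O)C1=C(O)C(C)(Br)C(=O)C(CC=C(C)C)(CC=C(C)C)C1=O | intermediate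
7 | (1R,5R,7R)-7-(2-hydroperoxypropan-2-yl)-2-hydroxy-1-methyl-5-(3-methylbut-2-en-1-yl)-3-(2-methylpropanoyl)bicyclo[3.2.1]oct-2-ene-4,8-dione (not isolated) | CC(C)=CC[C@@]12C[C@@H](C(C)(C)OO)[C@@](C)(C1=O)C(O)=C(C(=O)C(C)C)C2=O | intermediate
8 | (1R,5R,7R)-2-hydroxy-7-(2-hydroxypropan-2-yl)-1-methyl-5-(3-methylbut-2-en-1-yl)-3-(2-methylpropanoyl)bicyclo[3.2.1]oct-2-ene-4,8-dione | CC(C)=CC[C@@]12C[C@@H](C(C)(C)O)[C@@](C)(C1=O)C(O)=C(C(=O)C(C)C)C2=O | target

**Count and risks**
Total step count: 4. Longest linear sequence: 4 steps (1 → 3 → 5 → 6 → 8).

Step 4 (bears the label; highest risk). What may go wrong: poor discrimination between the two enantiotopic prenyl groups, through chelation of the metal on the C1–O flank or reaction of unbound radical, and endo instead of exo closure. Fallback (known chemistry): setting out from 6, the radical cyclization with O2 capture is run without metal salt and ligand (Et3B, O2, CH2Cl2, −78 to −40 °C; then Me2S), a racemic reaction of known type. It should give the exo alcohol as the racemate, that is 8 together with the (1S,5S,7S)-enantiomer F1, beside endo epimers that are removed on silica gel. Compound 8 is then separated from F1 by preparative chromatography on a chiral stationary phase (cellulose tris(3,5-dimethylphenylcarbamate)). The fallback comes back to the route at 8.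

Step 2. What may go wrong: alkylation at the methyl-bearing ring carbon or at oxygen, and over-alkylation, in place of the second C-alkylation at C6. Fallback: setting out from 3, Tsuji–Trost prenylation with methyl 3-methylbut-2-en-1-yl carbonate (2.2 equiv) and Pd(PPh3)4 in THF at 23 to 50 °C. O-allyl ethers re-ionise to the π-allyl palladium complex under these conditions, so the C-alkylated trione should accumulate under thermodynamic control, and neither base nor bromide is present. No compound outside the list is made (F0), and the fallback comes back to the route at 5.

Step 3. What may go wrong: loss of HBr from the tertiary bromide toward an exocyclic methylene trione, or transfer of electrophilic bromine to a prenyl double bond, before the radical step. Fallback: setting out from 5, selenenylation at C4 with PhSeCl and pyridine (CH2Cl2, −78 °C) gives the racemic 4-(phenylselanyl) trione F2. This is a non-electrophilic radical precursor of the type known for Lewis-acid-controlled group-transfer cyclization. Under the conditions of step 4 the ethyl radical attacks selenium, the same C4 radical results, and the sequence comes back to the route at 7 and from there to 8.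

**Further compounds**
F1 | step 4 | (1S,5S,7S)-2-hydroxy-7-(2-hydroxypropan-2-yl)-1-methyl-5-(3-methylbut-2-en-1-yl)-3-(2-methylpropanoyl)bicyclo[3.2.1]oct-2-ene-4,8-dione (enantiomer of 8) | CC(C)=CC[C@]12C[C@H](C(C)(C)O)[C@](C)(C1=O)C(O)=C(C(=O)C(C)C)C2=O
F0 | step 2 | none | none
F2 | step 3 | rac-3-hydroxy-4-methyl-6,6-bis(3-methylbut-2-en-1-yl)-2-(2-methylpropanoyl)-4-(phenylselanyl)cyclohex-2-ene-1,5-dione | CC(C)C(=O)C1=C(O)C(C)([Se]c2ccccc2)C(=O)C(CC=C(C)C)(CC=C(C)C)C1=O
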